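**Plan**
- Retrosynthesis: the formyl carbon is traced back to the methyl of a 2-isopropenyl group (allylic C–H oxidation), the two acyl–oxygen bonds are cut to a C3 alcohol and a silyl-protected side-chain alcohol, and then the C2–C3 bond of the dihydrofuran ring is cut.
- Enabling feature: in the dihydrofuran ring, C2 (bound to O1) and C3 (bearing the acyloxy oxygen) are neighbouring oxygenated carbons and C2 carries a 1,1-disubstituted alkene. This is the footprint of an O1-tethered γ-aryloxyallylstannane adding through its oxygen-bearing carbon to an ortho aldehyde with allyl transposition.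
- Forward order: the benzene ring is bought as methyl 5-acetyl-2-hydroxybenzoate. O1 is alkylated with methallyl chloride, the ketone reduced and silylated, the ester taken to the aldehyde and the allyl ether to the stannane. Step 7 closes the only ring that has to be built, and two acylations and a two-step allylic oxidation finish the route.
- Stereochemistry: the side-chain (S) centre comes from Ru-catalysed asymmetric transfer hydrogenation. C2/C3 trans comes from the open Lewis-acid transition state of the ring closure, and their absolute sense from the (R)-BINOL–Ti(OiPr)4 catalyst.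
- The future formyl carbon is carried as a methyl group, so that the allyl ether has a single oxygen-activated allylic position when it is lithiated.

Key step: step 7

Assumption: the sense of induction of (R)-1,1′-bi-2-naphthol [(R)-BINOL]–Ti(OiPr)4 in the ring closure is taken from intermolecular allylstannane additions to aryl aldehydes; should the first run show the opposite sense, (S)-BINOL is used in step 7.

**Route**

Step 1
Reactants: 1 methyl 5-acetyl-2-hydroxybenzoate; 2 3-chloro-2-methylprop-1-ene (methallyl chloride)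
Product: 3 methyl 5-acetyl-2-[(2-methylprop-2-en-1-yl)oxy]benzoate
Conditions: K2CO3, KI (cat.), DMF, 60 °C
Reagents that add atoms: 3-chloro-2-methylprop-1-ene (2), CC(=C)CCl
Why: Williamson etherification of the salicylate phenoxide with an allylic chloride (SN2, iodide-assisted), under which the methyl ketone and the ester are inert and the temperature is far below that of a Claisen rearrangement.

Step 2
Reactants: 3 methyl 5-acetyl-2-[(2-methylprop-2-en-1-yl)oxy]benzoate
Product: 4 methyl 5-[(1S)-1-hydroxyethyl]-2-[(2-methylprop-2-en-1-yl)oxy]benzoate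
Conditions: RuCl[(S,S)-TsDPEN](p-cymene) (1 mol%), HCO2H/Et3N (5:2), 30 °C
Reagents that add atoms: none
Why: Noyori–Ikariya asymmetric transfer hydrogenation, in which the (S,S)-TsDPEN ruthenium hydride delivers hydride to the face of the aryl methyl ketone that gives (S)-1-arylethanols, while the ester and the isolated alkene are not reduced.

Step 3
Reactants: 4 methyl 5-[(1S)-1-hydroxyethyl]-2-[(2-methylprop-2-en-1-yl)oxy]benzoate; 5 tert-butyldimethylsilyl chloride
Product: 6 methyl 5-[(1S)-1-{[tert-butyl(dimethyl)silyl]oxy}ethyl]-2-[(2-methylprop-2-en-1-yl)oxy]benzoate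
Conditions: TBSCl, imidazole, DMF, rt
Reagents that add atoms: tert-butyldimethylsilyl chloride (5), CC(C)(C)[Si](C)(C)Cl
Why: imidazole-promoted O-silylation of the only hydroxyl group, which leaves the C–O bond of the stereocentre untouched and gives an ether stable to hydride, organolithium and mild Lewis acid.

Step 4
Reactants: 6 methyl 5-[(1S)-1-{[tert-butyl(dimethyl)silyl]oxy}ethyl]-2-[(2-methylprop-2-en-1-yl)oxy]benzoate
Product: 7 {5-[(1S)-1-{[tert-butyl(dimethyl)silyl]oxy}ethyl]-2-[(2-methylprop-2-en-1-yl)oxy]phenyl}methanol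
Conditions: LiAlH4, THF, 0 °C; H2O work-up
Reagents that add atoms: none
Why: hydride reduction of the methyl ester to the benzylic alcohol, to which the silyl ether, the aryl allyl ether and the terminal alkene are inert.

Step 5
Reactants: 7 {5-[(1S)-1-{[tert-butyl(dimethyl)silyl]oxy}ethyl]-2-[(2-methylprop-2-en-1-yl)oxy]phenyl}methanol; 8 tributyltin chloride
Product: 10 {5-[(1S)-1-{[tert-butyl(dimethyl)silyl]oxy}ethyl]-2-{[(1Z)-2-methyl-3-(tributylstannyl)prop-1-en-1-yl]oxy}phenyl}methanol, via dilithio species 9 (not isolated)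
Conditions: sec-BuLi (2.2 equiv), N,N,N′,N′-tetramethylethylenediamine (TMEDA), THF, −78 °C; Bu3SnCl (1.1 equiv), −78 °C; H2O; Et3N-buffered silica
Reagents that add atoms: tributyltin chloride (8), CCCC[Sn](Cl)(CCCC)CCCC
Why: allyl ether α-lithiation followed by γ-stannylation, in which the first equivalent of sec-BuLi forms the lithium alkoxide, the second removes a proton from the only oxygen-activated allylic position (OCH2), and the internally chelated oxyallyl lithium 9 should be stannylated at the carbon terminus remote from oxygen to give the (Z)-γ-aryloxyallylstannane.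

Step 6
Reactants: 10 {5-[(1S)-1-{[tert-butyl(dimethyl)silyl]oxy}ethyl]-2-{[(1Z)-2-methyl-3-(tributylstannyl)prop-1-en-1-yl]oxy}phenyl}methanol
Product: 11 5-[(1S)-1-{[tert-butyl(dimethyl)silyl]oxy}ethyl]-2-{[(1Z)-2-methyl-3-(tributylstannyl)prop-1-en-1-yl]oxy}benzaldehyde
Conditions: SO3·pyridine, DMSO, Et3N, CH2Cl2, 0 °C; used directly in step 7
Reagents that add atoms: none
Why: Parikh–Doering oxidation of the benzylic alcohol, whose basic, non-acidic medium is the usual choice in the presence of an enol ether and an allylstannane.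

Step 7
Reactants: 11 5-[(1S)-1-{[tert-butyl(dimethyl)silyl]oxy}ethyl]-2-{[(1Z)-2-methyl-3-(tributylstannyl)prop-1-en-1-yl]oxy}benzaldehyde
Product: 13 (2R,3S)-5-[(1S)-1-{[tert-butyl(dimethyl)silyl]oxy}ethyl]-2-(prop-1-en-2-yl)-2,3-dihydro-1-benzofuran-3-ol, via tributylstannyl ether 12 (not isolated)
Conditions: (R)-BINOL (40 mol%), Ti(OiPr)4 (20 mol%), 4 Å molecular sieves, CH2Cl2, −20 °C; aq. NaHCO3
Reagents that add atoms: none
Why: Proposed new method: the titanium–BINOL Lewis acid binds the aldehyde oxygen of 11, the oxygen-bearing enol-ether carbon of the tethered allylstannane attacks the carbonyl carbon through an open SE2′ transition state, and the C–Sn bond at the far allyl terminus breaks to leave the isopropenyl group and the stannyl ether 12, which aqueous work-up hydrolyses to 13. The closest known reactions are the BF3·OEt2-promoted intramolecular γ-alkoxyallylstannane–aldehyde cyclisation to trans-2-alkenyl-3-hydroxy cyclic ethers and the intermolecular BINOL–Ti(OiPr)4-catalysed (Keck) allylstannane addition; joining them in a five-membered, catalyst-controlled closure is the untested part. The dihydrofuran ring closes in the 5-exo-trig mode at the carbonyl carbon, with the enol-ether double bond exocyclic to the ring being formed. C3 is set by the aldehyde face that the (R)-BINOL complex leaves open, and C2 follows from it because the Lewis-acid-bound carbonyl oxygen should sit anti to the 2-methylallyl unit in the open transition state, which places O3 and the isopropenyl group trans. The step needs enantioface selectivity at the aldehyde (the silyloxyethyl centre is too far away to help), attack through the oxygen-bearing allyl terminus and survival of two ionisable benzylic C–O bonds. The ortho placement of aldehyde and enol ether on the arene allows only the five-membered closure, and the weak Lewis acid at low temperature should spare the C3 alcohol from elimination to the benzofuran and the silyl ether from ionisation.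

Step 8
Reactants: 13 (2R,3S)-5-[(1S)-1-{[tert-butyl(dimethyl)silyl]oxy}ethyl]-2-(prop-1-en-2-yl)-2,3-dihydro-1-benzofuran-3-ol; 14 3-methylbutanoyl chloride (isovaleryl chloride)
Product: 15 (2R,3S)-5-[(1S)-1-{[tert-butyl(dimethyl)silyl]oxy}ethyl]-2-(prop-1-en-2-yl)-2,3-dihydro-1-benzofuran-3-yl 3-methylbutanoate
Conditions: isovaleryl chloride, pyridine, 4-(dimethylamino)pyridine (DMAP, cat.), CH2Cl2, 0 °C
Reagents that add atoms: 3-methylbutanoyl chloride (14), CC(C)CC(=O)Cl
Why: DMAP-catalysed O-acylation of the secondary benzylic alcohol, which forms the ester at oxygen without breaking the C3–O bond, so the configuration at C3 is retained.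

Step 9
Reactants: 15 (2R,3S)-5-[(1S)-1-{[tert-butyl(dimethyl)silyl]oxy}ethyl]-2-(prop-1-en-2-yl)-2,3-dihydro-1-benzofuran-3-yl 3-methylbutanoate
Product: 16 (2R,3S)-5-[(1S)-1-hydroxyethyl]-2-(prop-1-en-2-yl)-2,3-dihydro-1-benzofuran-3-yl 3-methylbutanoate
Conditions: Bu4NF, AcOH, THF, 0 °C to rt
Reagents that add atoms: none
Why: fluoride-induced cleavage of the Si–O bond, buffered with acetic acid so that the C3 ester is neither cleaved nor eliminated and the benzylic C–O bond of the side chain is not ionised.

Step 10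
Reactants: 16 (2R,3S)-5-[(1S)-1-hydroxyethyl]-2-(prop-1-en-2-yl)-2,3-dihydro-1-benzofuran-3-yl 3-methylbutanoate; 17 acetic anhydride
Product: 18 (2R,3S)-5-[(1S)-1-(acetyloxy)ethyl]-2-(prop-1-en-2-yl)-2,3-dihydro-1-benzofuran-3-yl 3-methylbutanoate
Conditions: Ac2O, pyridine, DMAP (cat.), CH2Cl2, 0 °C
Reagents that add atoms: acetic anhydride (17), CC(=O)OC(C)=O
Why: DMAP-catalysed acetylation at oxygen under basic conditions, which keeps the (S) configuration of the electron-rich benzylic centre because no cation is formed there.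

Step 11
Reactants: 18 (2R,3S)-5-[(1S)-1-(acetyloxy)ethyl]-2-(prop-1-en-2-yl)-2,3-dihydro-1-benzofuran-3-yl 3-methylbutanoate; 19 tert-butyl hydroperoxide
Product: 20 (2R,3S)-5-[(1S)-1-(acetyloxy)ethyl]-2-(3-hydroxyprop-1-en-2-yl)-2,3-dihydro-1-benzofuran-3-yl 3-methylbutanoate
Conditions: SeO2 (cat.), t-BuOOH, CH2Cl2, rt; any enal already formed is carried on with the alcohol
Reagents that add atoms: tert-butyl hydroperoxide (19), CC(C)(C)OO, whose oxygen atom is handed on by SeO2, O=[Se]=O
Why: Riley-type allylic oxidation (ene reaction of SeO2, [2,3]-sigmatropic shift, hydrolysis, with t-BuOOH re-oxidising selenium), in which the methyl group of a 1,1-disubstituted alkene reacts in preference to the allylic methine C2–H, as is known for 2-isopropenyl-2,3-dihydrobenzofurans, and the neutral room-temperature medium should leave both benzylic esters intact.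

Step 12
Reactants: 20 (2R,3S)-5-[(1S)-1-(acetyloxy)ethyl]-2-(3-hydroxyprop-1-en-2-yl)-2,3-dihydro-1-benzofuran-3-yl 3-methylbutanoate
Product: 21 (2R,3S)-5-[(1S)-1-(acetyloxy)ethyl]-2-(3-oxoprop-1-en-2-yl)-2,3-dihydro-1-benzofuran-3-yl 3-methylbutanoate
Conditions: MnO2 (excess), CH2Cl2, rt
Reagents that add atoms: none
Why: MnO2 oxidation of the primary allylic alcohol to the 2-substituted acrolein on a neutral surface, which avoids base-induced migration of the exocyclic double bond and loss of the C3 ester.

**Compound list**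
1 | methyl 5-acetyl-2-hydroxybenzoate | COC(=O)c1cc(C(C)=O)ccc1O | starting material
2 | 3-chloro-2-methylprop-1-ene | CC(=C)CCl | starting material
3 | methyl 5-acetyl-2-[(2-methylprop-2-en-1-yl)oxy]benzoate | COC(=O)c1cc(C(C)=O)ccc1OCC(C)=C | intermediate
4 | methyl 5-[(1S)-1-hydroxyethyl]-2-[(2-methylprop-2-en-1-yl)oxy]benzoate | COC(=O)c1cc([C@H](C)O)ccc1OCC(C)=C | intermediate
5 | tert-butyldimethylsilyl chloride | CC(C)(C)[Si](C)(C)Cl | starting material
6 | methyl 5-[(1S)-1-{[tert-butyl(dimethyl)silyl]oxy}ethyl]-2-[(2-methylprop-2-en-1-yl)oxy]benzoate | COC(=O)c1cc([C@H](C)O[Si](C)(C)C(C)(C)C)ccc1OCC(C)=C | intermediate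
7 | {5-[(1S)-1-{[tert-butyl(dimethyl)silyl]oxy}ethyl]-2-[(2-methylprop-2-en-1-yl)oxy]phenyl}methanol | OCc1cc([C@H](C)O[Si](C)(C)C(C)(C)C)ccc1OCC(C)=C | intermediate
8 | tributyltin chloride | CCCC[Sn](Cl)(CCCC)CCCC | starting material
9 | O,C-dilithio species of 7 (lithium alkoxide, lithiated at the OCH2 carbon; delocalised allyl anion drawn in its α-lithio form) | [Li]OCc1cc([C@H](C)O[Si](C)(C)C(C)(C)C)ccc1OC([Li])C(C)=C | intermediate (not isolated)
10 | {5-[(1S)-1-{[tert-butyl(dimethyl)silyl]oxy}ethyl]-2-{[(1Z)-2-methyl-3-(tributylstannyl)prop-1-en-1-yl]oxy}phenyl}methanol | OCc1cc([C@H](C)O[Si](C)(C)C(C)(C)C)ccc1O/C=C(/C)C[Sn](CCCC)(CCCC)CCCC | intermediate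
11 | 5-[(1S)-1-{[tert-butyl(dimethyl)silyl]oxy}ethyl]-2-{[(1Z)-2-methyl-3-(tributylstannyl)prop-1-en-1-yl]oxy}benzaldehyde | O=Cc1cc([C@H](C)O[Si](C)(C)C(C)(C)C)ccc1O/C=C(/C)C[Sn](CCCC)(CCCC)CCCC | intermediate
12 | tributyl{[(2R,3S)-5-[(1S)-1-{[tert-butyl(dimethyl)silyl]oxy}ethyl]-2-(prop-1-en-2-yl)-2,3-dihydro-1-benzofuran-3-yl]oxy}stannane | C=C(C)[C@H]1Oc2ccc([C@H](C)O[Si](C)(C)C(C)(C)C)cc2[C@@H]1O[Sn](CCCC)(CCCC)CCCC | intermediate (not isolated)
13 | (2R,3S)-5-[(1S)-1-{[tert-butyl(dimethyl)silyl]oxy}ethyl]-2-(prop-1-en-2-yl)-2,3-dihydro-1-benzofuran-3-ol | C=C(C)[C@H]1Oc2ccc([C@H](C)O[Si](C)(C)C(C)(C)C)cc2[C@@H]1O | intermediate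
14 | 3-methylbutanoyl chloride | CC(C)CC(=O)Cl | starting material
15 | (2R,3S)-5-[(1S)-1-{[tert-butyl(dimethyl)silyl]oxy}ethyl]-2-(prop-1-en-2-yl)-2,3-dihydro-1-benzofuran-3-yl 3-methylbutanoate | C=C(C)[C@H]1Oc2ccc([C@H](C)O[Si](C)(C)C(C)(C)C)cc2[C@@H]1OC(=O)CC(C)C | intermediate
16 | (2R,3S)-5-[(1S)-1-hydroxyethyl]-2-(prop-1-en-2-yl)-2,3-dihydro-1-benzofuran-3-yl 3-methylbutanoate | C=C(C)[C@H]1Oc2ccc([C@H](C)O)cc2[C@@H]1OC(=O)CC(C)C | intermediate
17 | acetic anhydride | CC(=O)OC(C)=O | starting material
18 | (2R,3S)-5-[(1S)-1-(acetyloxy)ethyl]-2-(prop-1-en-2-yl)-2,3-dihydro-1-benzofuran-3-yl 3-methylbutanoate | C=C(C)[C@H]1Oc2ccc([C@H](C)OC(C)=O)cc2[C@@H]1OC(=O)CC(C)C | intermediate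
19 | tert-butyl hydroperoxide | CC(C)(C)OO | starting material
20 | (2R,3S)-5-[(1S)-1-(acetyloxy)ethyl]-2-(3-hydroxyprop-1-en-2-yl)-2,3-dihydro-1-benzofuran-3-yl 3-methylbutanoate | C=C(CO)[C@H]1Oc2ccc([C@H](C)OC(C)=O)cc2[C@@H]1OC(=O)CC(C)C | intermediate
21 | (2R,3S)-5-[(1S)-1-(acetyloxy)ethyl]-2-(3-oxoprop-1-en-2-yl)-2,3-dihydro-1-benzofuran-3-yl 3-methylbutanoate | C=C(C=O)[C@H]1Oc2ccc([C@H](C)OC(C)=O)cc2[C@@H]1OC(=O)CC(C)C | target

**Step count**
Total: 12 steps. Longest linear sequence: 12 steps, from methyl 5-acetyl-2-hydroxybenzoate.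

**Steps most likely to fail**

1. Step 7 (proposed new method). What may go wrong: poor facial discrimination at the aldehyde and slow turnover. The weak titanium Lewis acid may not organise an addition whose tether already fixes much of the geometry, so both trans diastereomers may form, and a sluggish reaction leaves time for protodestannylation. Fallback by known chemistry, setting out from 11 and coming back at 13: the ring is closed with BF3·OEt2 in CH2Cl2 at −78 °C (aq. NaHCO3 work-up), the established achiral protocol for this cyclisation type. This should give 13 together with the (2S,3R) trans diastereomer F1 in comparable amounts. The mixture is esterified with (1S)-camphanic chloride (pyridine, DMAP, CH2Cl2). The (2R,3S) camphanate F2 is separated from the (2S,3R) camphanate F3 by chromatography or crystallisation, and methanolysis of F2 (K2CO3, MeOH, rt) returns 13. Stereocontrol thus passes from the catalyst to a classical separation of covalent diastereomers.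

2. Step 5. What may go wrong: incomplete or misdirected metalation. The lithium alkoxide formed first may aggregate and slow the second deprotonation, sec-BuLi may displace the aryloxide in an SN2′ sense instead of removing the allylic proton, and the hydroxy enol-ether stannane may acetalise or lose tin on contact with acid during isolation and oxidation. Fallback, setting out from 7 and coming back at 11: oxidation with MnO2 in CH2Cl2 gives the methallyloxy benzaldehyde F4 before any tin is present. Lithium 4-methylpiperazin-1-ide (1-methylpiperazine, n-BuLi, THF, −40 °C) adds to the formyl group to give the lithium α-amino alkoxide F5 as an in situ protecting group. sec-BuLi/TMEDA at −78 °C lithiates the allyl ether to the allyllithium F6, Bu3SnCl gives the stannylated amino alkoxide F7, and aqueous work-up releases 11 directly. The free alcohol 10 and the oxidation of step 6 are avoided.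

3. Step 11. What may go wrong: loss of site selectivity or of the esters in the allylic oxidation, through ene attack at the allylic C2–H instead of the methyl group, over-oxidation, or ionisation of the two benzylic esters by selenous acid. Fallback, setting out from 18 and coming back at 21: ene-type allylic chlorination with N-chlorosuccinimide and PhSeCl (cat.) in CH2Cl2 at rt, chosen to avoid free hypochlorous acid that could chlorinate the aryl ether ring, should give the allylic chloride F8. Oxidation of F8 with trimethylamine N-oxide in DMSO (amine-oxide variant of the Kornblum oxidation) leads straight to 21, bypassing 20 and step 12.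

**Further compounds**
F1 | step 7 | (2S,3R)-5-[(1S)-1-{[tert-butyl(dimethyl)silyl]oxy}ethyl]-2-(prop-1-en-2-yl)-2,3-dihydro-1-benzofuran-3-ol | C=C(C)[C@@H]1Oc2ccc([C@H](C)O[Si](C)(C)C(C)(C)C)cc2[C@H]1O
F2 | step 7 | (2R,3S)-5-[(1S)-1-{[tert-butyl(dimethyl)silyl]oxy}ethyl]-2-(prop-1-en-2-yl)-2,3-dihydro-1-benzofuran-3-yl (1S,4R)-4,7,7-trimethyl-3-oxo-2-oxabicyclo[2.2.1]heptane-1-carboxylate | C=C(C)[C@H]1Oc2ccc([C@H](C)O[Si](C)(C)C(C)(C)C)cc2[C@@H]1OC(=O)[C@@]34CC[C@@](C)(C(=O)O3)C4(C)C
F3 | step 7 | (2S,3R)-5-[(1S)-1-{[tert-butyl(dimethyl)silyl]oxy}ethyl]-2-(prop-1-en-2-yl)-2,3-dihydro-1-benzofuran-3-yl (1S,4R)-4,7,7-trimethyl-3-oxo-2-oxabicyclo[2.2.1]heptane-1-carboxylate | C=C(C)[C@@H]1Oc2ccc([C@H](C)O[Si](C)(C)C(C)(C)C)cc2[C@H]1OC(=O)[C@@]34CC[C@@](C)(C(=O)O3)C4(C)C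
F4 | step 5 | 5-[(1S)-1-{[tert-butyl(dimethyl)silyl]oxy}ethyl]-2-[(2-methylprop-2-en-1-yl)oxy]benzaldehyde | O=Cc1cc([C@H](C)O[Si](C)(C)C(C)(C)C)ccc1OCC(C)=C
F5 | step 5 | lithium {5-[(1S)-1-{[tert-butyl(dimethyl)silyl]oxy}ethyl]-2-[(2-methylprop-2-en-1-yl)oxy]phenyl}(4-methylpiperazin-1-yl)methanolate (either configuration at the aminal carbon) | [Li]OC(N1CCN(C)CC1)c1cc([C@H](C)O[Si](C)(C)C(C)(C)C)ccc1OCC(C)=C
F6 | step 5 | allyllithium derived from F5 by lithiation at the OCH2 carbon (drawn in its α-lithio form) | [Li]OC(N1CCN(C)CC1)c1cc([C@H](C)O[Si](C)(C)C(C)(C)C)ccc1OC([Li])C(C)=C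
F7 | step 5 | lithium {5-[(1S)-1-{[tert-butyl(dimethyl)silyl]oxy}ethyl]-2-{[(1Z)-2-methyl-3-(tributylstannyl)prop-1-en-1-yl]oxy}phenyl}(4-methylpiperazin-1-yl)methanolate | [Li]OC(N1CCN(C)CC1)c1cc([C@H](C)O[Si](C)(C)C(C)(C)C)ccc1O/C=C(/C)C[Sn](CCCC)(CCCC)CCCC
F8 | step 11 | (2R,3S)-5-[(1S)-1-(acetyloxy)ethyl]-2-(3-chloroprop-1-en-2-yl)-2,3-dihydro-1-benzofuran-3-yl 3-methylbutanoate | C=C(CCl)[C@H]1Oc2ccc([C@H](C)OC(C)=O)cc2[C@@H]1OC(=O)CC(C)C
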